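## Structural features

The target is a 2,3,4-trisubstituted oxolane (O1, C2 to C5). C2 carries guaiacyl ring B, C3 a hydroxymethyl group, and C4 is a fully substituted carbinol bearing a hydroxyl and, through the methylene C7, guaiacyl ring A. C2 (S), C3 (R) and C4 (S) are contiguous: ring B is trans to the C3 hydroxymethyl, which is cis to C7 and trans to the C4 hydroxyl. The para oxygen of ring B is etherified by C8'' of a 1-arylpropane-1,3-diol unit (ring C on C7'', hydroxymethyl C9''). Its adjacent centres C7'' (S) and C8'' (R) are anti (erythro) and too remote from the core to be controlled by it. The fragile groups are the C2–O1 benzylic ether (acid ionises it, with epimerisation at C2 or Friedel–Crafts closure by ring A to an aryltetralin), the C7'' benzylic alcohol, both benzylic C–O bonds under hydrogenolysis, and the two free phenols. The real difficulty is the tetrasubstituted C4 next to C3 in defined relative and absolute configuration, together with the distinction of three guaiacyl oxygens and independent control of the side-chain pair. The key step exploits the chain C5–C4–C3–hydroxymethyl carbon, oxygenated at C5, at C4 and at the terminal carbon. This is the pattern of a 3-alkoxy-5-alkoxybutenolide: C5 as lactone carbonyl, C4 as α-carbon, C3 as β-carbon, the hydroxymethyl carbon as acetal carbon. C3 is therefore an acceptor site for C2 (an acyl anion carrying ring B) and C4 a donor site for C7 (the ring A benzyl halide).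

## Logic of the disconnections

28 ⇒ 27. Three O–benzyl bonds are cut: ring A phenol, ring C phenol and the C4 tertiary oxygen. All three oxygens must stay masked through organolithium, hydride, Lewis acid and Mitsunobu chemistry, and one neutral last operation frees them together. The gain is that no phenol has to be distinguished late. The demand is that hydrogenolysis spares the C2–O1 and C7''–O benzylic bonds.

27 ⇒ 26 ⇒ 25 ⇒ 22 + 23. The cut is C7''–C8'' (aldol), after adjusting C9'' from hydroxymethyl back to an acyl imide and inverting C7''. The core cannot relay stereochemistry to the side chain, so an auxiliary must. The boron aldol of an aryloxyacetyl imide gives the syn pair reliably, whereas 28 needs the anti pair. C8'' is therefore set in 25 and C7'' is inverted through 26. The side chain shrinks to 23 and a two-carbon unit. The demands are that the aldol tolerates the free primary hydroxyl and that the inversion is a clean SN2 event at an electron-rich benzylic carbon.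

22 ⇒ 20 + 21 and 20 ⇒ 19. The aryl O–CH2 bond and then the O–Si bond are cut. Once the silyl group is removed, the ring B phenol is the only acidic hydroxyl, so carbonate-mediated alkylation is selective. The silyl group is orthogonal to the benzyl ethers on ring A and on the C4 oxygen.

19 ⇒ 18. The O1–C2 bond is cut. C2 is benzylic and para-oxygenated, so its hydroxyl ionises easily and the C5 hydroxyl can close the ring. The C2 configuration then follows from C3 under equilibrating conditions, so the carbinol need not be made selectively. The ring is traded for an acyclic triol. The demand is that oxygen capture outruns Friedel–Crafts attack by ring A.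

18 ⇒ 17 ⇒ 16. This is a redox adjustment: the C2 carbinol from a ketone from a dithiane, and the C5 and C3 hydroxymethyl groups from a lactone carbonyl and a menthyl acetal. It reveals a lactone in which C3 and C4 sit in a ring next to a removable stereocentre. One hydride reagent must do three reductions and release 3, and unmasking the ketone must not epimerise C3.

16 ⇒ 11 + 7 + 13. The C2–C3 and C4–C7 bonds are cut. Both new stereocentres arise in one flask from a single existing one, and three fragments of similar size are joined. The descriptors of 7 (5R) and of 16 (3S,4R,5R) were checked against 28: they map onto C3 (R) and C4 (S), so no structural correction is needed. The demands are 1,4-addition to a β-carbon deactivated by the α-alkoxy group and C-alkylation of a crowded tetrasubstituted enolate.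

7 ⇒ 6 ⇒ 5 ⇒ 4 ⇒ 2 + 3, and 2 ⇒ 1. The enol ether double bond comes from β-elimination of benzyl alcohol from a bis-benzyl ether, which comes from a cis-diol. This route to the α-oxygenated acceptor is preferred to an epoxide-to-enol isomerisation because its regiochemistry is unambiguous: the only acidic C–H is α to the carbonyl and the only β leaving group sits on the future C3. The acetal centre comes from crystallisation of the menthyl acetal of the photo-oxygenation product of 1. The elimination must leave the acetal centre untouched.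

11 ⇒ 9 + 10, 9 ⇒ 8, and 13 ⇒ 12. These are routine C–S, O–Si and C–Br disconnections to commodity aromatics. The silyl ether must survive n-BuLi and the bromide must be used fresh.

## Other disconnections considered

Alternative 1: The cut is C4–C7, made by light. The precursor A2 is a 4-oxo-oxolane with C2 and C3 already set, ring B as an aryl mesylate, and the C3 hydroxymethyl oxygen carrying the ring A benzyl group as an ether. In the forward step the excited C4 carbonyl would abstract the benzylic, oxygen-activated δ-hydrogen of that ether through a seven-membered transition state. The 1,5-biradical would close to the cis-fused bicyclic alcohol A1 (Norrish–Yang cyclisation). Hydrogenolysis of the temporary benzylic C–O bond would then release the C3 hydroxymethyl and leave ring A on C7.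
- In favour: the cis ring fusion ties C4 to C3 exactly as required; the tertiary hydroxyl appears unprotected; the key step needs no reagent.
- Against: α-cleavage of the α-alkoxy ketone and abstraction at other oxygen-activated C–H bonds compete with a δ-abstraction that is slower than γ-abstraction. A2 has an epimerisable C3 next to the ketone and must itself be made enantiopure with C2 and C3 set. A1 holds two benzylic C–O bonds of the same kind, and opening only the ring A one rests on the deactivating mesylate alone, which must later be removed.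
- Comparison: on structure the alternative is the better at C4 (no tertiary benzyl ether to carry) and the equal at C2. On mechanism an excited-state radical pair with several exit channels stands against an ionic sequence whose selectivity the substrate enforces. On step economy the count after the key step is about equal, and the way to A2 is not shorter than the way to 7, 11 and 13.

Alternative 2: O1–C2 and C3–C4 are cut in one operation, giving hydroxy ketone A4 and the ring B cinnamaldehyde A5. In the forward step a diarylprolinol silyl ether amine would form an iminium ion with A5. The hydroxyl of A4 would add to its β-carbon (O1–C2), and the enamine would close on the ketone in a 5-exo aldol (C3–C4). The product is aldehyde A3, whose formyl carbon is the future C3 hydroxymethyl.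
- In favour: two achiral fragments, the ring and three stereocentres in one catalytic step, no tertiary ether, no stoichiometric auxiliary for the core.
- Against: aliphatic alcohols add weakly and reversibly to iminium ions, and the electron-rich ring B enal is a poor acceptor, so conversion and selectivity at C2 are both in doubt. The aldol makes a tertiary carbinol from a ketone flanked by two similar methylene groups, with no clear element placing the hydroxyl trans to the formyl group. A4 can enter enamine self-condensation. A3 is a β-hydroxy aldehyde that can epimerise at C3 or revert.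
- Comparison: on structure the two plans are equal in the endgame (same ring A and ring B protection, same side-chain steps). On step economy and on catalytic versus auxiliary control the alternative is the better. On mechanism the chosen plan has the more predictable course, because each centre is relayed from one crystalline acetal centre.

Alternative 3: O1–C2 is cut, as in the chosen plan, but from the methylene oxidation level of C2. The precursor is the acyclic triol A7, with C3 and C4 set, ring A as a pivalate and ring B as a benzyl ether. In the forward step 2,3-dichloro-5,6-dicyano-1,4-benzoquinone would remove hydride from the benzylic CH2 of the more electron-rich ring B, and the C5 hydroxyl would capture the cation to give A6.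
- In favour: no dithiane, mercury salt or hydride step is spent on C2, which is a better redox economy. C2 is set by the same thermodynamic preference as in the chosen plan, which is equal. The pivalate deactivates ring A towards both oxidation and Friedel–Crafts closure, a better guard than the ring A benzyl ether of the chosen plan. The tertiary hydroxyl stays free.
- Against: the new C2–H of A6 is benzylic and α to oxygen, so it is more easily oxidised than the C–H it came from, and over-oxidation to a ring-opened ketone must be outrun. A7 still needs C3 and C4, including the tertiary carbinol, in enantiopure form. If made by the same butenolide chemistry it would need a benzyl anion in place of the dithiane anion, which adds less cleanly. The hard part is moved, not removed.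
- Comparison: on structure equal or better (free tertiary alcohol, deactivated ring A). On mechanism the same cation is reached by hydride abstraction and not by ionisation, with a narrower chemoselectivity window. On step economy probably one or two steps shorter after the core, but with no assured route to A7.

Key step: step 9

Remark on the chemistry: 12, 21 and 23 are taken as catalogue compounds, and the carbinol centre made in step 11 is carried as a mixture because step 12 re-forms C2.

## Route

Step 1
Reactants: 1 furfural
Product: 2 5-hydroxyfuran-2(5H)-one (racemic lactol)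
Conditions: O2, hν (visible), rose bengal (sensitiser, cat.), MeOH, rt
Reagents that add atoms: oxygen, O=O
Why: Dye-sensitised [4+2] addition of singlet oxygen to the furan, then methanolysis with loss of the formyl carbon as methyl formate, is the standard photo-oxygenation of furfural to the hydroxybutenolide; the lactol centre is not controlled here.

Step 2
Reactants: 2 5-hydroxyfuran-2(5H)-one; 3 (−)-menthol
Product: 4 (5R)-5-[(1R,2S,5R)-menthyloxy]furan-2(5H)-one
Conditions: camphorsulfonic acid (cat.), toluene, reflux, Dean–Stark; crystallise from hexane, mother liquor re-equilibrated with acid and recycled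
Reagents that add atoms: none
Why: Acid-catalysed acetalisation of the lactol gives both C5 epimers, which interconvert under acid; the (5R) epimer is the crystalline one, so crystallisation-driven enrichment sets the acetal centre.

Step 3
Reactants: 4 (5R)-5-(menthyloxy)furan-2(5H)-one
Product: 5 (3S,4R,5R)-3,4-dihydroxy-5-(menthyloxy)dihydrofuran-2(3H)-one (cis-diol, both hydroxyls trans to the menthyloxy group)
Conditions: OsO4 (cat.), N-methylmorpholine N-oxide, citric acid, t-BuOH/H2O, rt
Reagents that add atoms: N-methylmorpholine N-oxide, C[N+]1([O-])CCOCC1; water, O (both hydroxyl oxygens are relayed through OsO4, O=[Os](=O)(=O)=O)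
Why: Upjohn cis-dihydroxylation of the butenolide on the face away from the C5 menthyloxy group; the two new centres are transient and are removed in step 5.

Step 4
Reactants: 5 cis-diol lactone
Product: 6 (3S,4R,5R)-3,4-bis(benzyloxy)-5-(menthyloxy)dihydrofuran-2(3H)-one
Conditions: BnBr, Ag2O, 4 Å MS, CH2Cl2, rt, dark
Reagents that add atoms: benzyl bromide, BrCc1ccccc1
Why: Silver-oxide-promoted Williamson benzylation is a near-neutral way to etherify hydroxy lactones and esters that would eliminate or open under alkoxide conditions; no centre is touched.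

Step 5
Reactants: 6 bis(benzyl ether) lactone
Product: 7 (5R)-3-(benzyloxy)-5-[(1R,2S,5R)-menthyloxy]furan-2(5H)-one
Conditions: DBU, CH2Cl2, 0 °C, short contact
Reagents that add atoms: none
Why: E1cB β-elimination as known for 2,3-di-O-alkyl aldono-1,4-lactones: the only acidic proton is α to the carbonyl and the only β leaving group is the C4 benzyloxy group, so the 3-benzyloxy butenolide is the single regiochemical outcome; the C5 acetal centre is not involved.

Step 6
Reactants: 8 vanillin
Product: 9 3-methoxy-4-[(triisopropylsilyl)oxy]benzaldehyde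
Conditions: i-Pr3SiCl, imidazole, DMF, rt
Reagents that add atoms: triisopropylsilyl chloride, CC(C)[Si](Cl)(C(C)C)C(C)C
Why: Standard silylation of a phenol; the bulky silyl ether withstands n-BuLi, hydride and mild acid and is orthogonal to benzyl ethers.

Step 7
Reactants: 9 silylated vanillin; 10 propane-1,3-dithiol
Product: 11 2-{3-methoxy-4-[(triisopropylsilyl)oxy]phenyl}-1,3-dithiane
Conditions: BF3·OEt2 (cat.), CH2Cl2, 0 °C
Reagents that add atoms: none
Why: Lewis-acid-catalysed thioacetalisation of an aromatic aldehyde; the hindered aryl silyl ether survives catalytic BF3 at 0 °C.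

Step 8
Reactants: 12 [4-(benzyloxy)-3-methoxyphenyl]methanol
Product: 13 4-(benzyloxy)-3-methoxybenzyl bromide
Conditions: PBr3, Et2O, 0 °C; used fresh
Reagents that add atoms: phosphorus tribromide, BrP(Br)Br
Why: Conversion of an electron-rich benzylic alcohol into the bromide through its phosphite ester; the aryl benzyl ether is inert.

Step 9
Reactants: 11 ring B dithiane; 7 (5R)-3-(benzyloxy)-5-(menthyloxy)furan-2(5H)-one; 13 ring A benzyl bromide
Product: 16 (3S,4R,5R)-3-(benzyloxy)-3-[4-(benzyloxy)-3-methoxybenzyl]-4-(2-{3-methoxy-4-[(triisopropylsilyl)oxy]phenyl}-1,3-dithian-2-yl)-5-[(1R,2S,5R)-menthyloxy]dihydrofuran-2(3H)-one, via 2-lithio-1,3-dithiane 14 (not isolated), via lithium lactone enolate 15 (not isolated)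
Conditions: n-BuLi, THF, −78 → −20 °C; 7, −78 °C; then 13, DMPU, −78 → −40 °C; NH4Cl (aq)
Reagents that add atoms: none
Why: n-BuLi removes the doubly sulfur-stabilised benzylic proton of 11; anion 14, an acyl anion equivalent for C2, adds 1,4 to 7, and the lithium enolate 15 is C-benzylated by 13 in an SN2 step, so C2–C3 and C4–C7 form in one flask. The closest known reaction type is the tandem conjugate addition and enolate alkylation of 5-alkoxybutenolides with lithiated 2-aryl-1,3-dithianes, the 3-benzyloxy group being a spectator extension. No ring is closed. C3 of the target (lactone C4, R) is controlled by the C5 acetal centre, because the nucleophile enters anti to the menthyloxy group. C4 of the target (lactone C3, S) is controlled by the new neighbour, because the planar α-benzyloxy enolate is alkylated on the face away from the bulky dithianyl group, which puts C7 trans to it and the oxygen cis. The step needs 1,4- over 1,2-addition and over γ-deprotonation, secured by the soft delocalised anion at −78 °C, and C- over O-alkylation, secured by the lithium counter-ion, the reactive benzylic bromide and DMPU.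

Step 10
Reactants: 16 dithianyl lactone
Product: 17 (3S,4R,5R)-3-(benzyloxy)-3-[4-(benzyloxy)-3-methoxybenzyl]-4-{3-methoxy-4-[(triisopropylsilyl)oxy]benzoyl}-5-(menthyloxy)dihydrofuran-2(3H)-one
Conditions: HgO, BF3·OEt2, THF/H2O, rt
Reagents that add atoms: water, O (carbonyl oxygen, drawn from the pool formed by water and HgO, O=[Hg])
Why: Mercury-assisted hydrolysis is the reliable way to open hindered 2,2-disubstituted dithianes in this lactone class; the medium is non-basic, so the C–H between ketone and acetal is not epimerised, and the ethers, silyl ether and lactone acetal survive.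

Step 11
Reactants: 17 keto lactone
Product: 18 (2S,3R)-2-(benzyloxy)-2-[4-(benzyloxy)-3-methoxybenzyl]-3-(hydroxy{3-methoxy-4-[(triisopropylsilyl)oxy]phenyl}methyl)butane-1,4-diol (both carbinol epimers)
Conditions: LiAlH4, THF, 0 °C → rt; Fieser work-up
Reagents that add atoms: none
Why: Hydride reduces the ketone to the C2 carbinol and the lactone to the C5 alcohol; the freed menthyl hemiacetal collapses to an aldehyde that is reduced to the C3 hydroxymethyl, releasing menthol. Benzyl and aryl silyl ethers are inert, and C3 and C4 are not touched.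

Step 12
Reactants: 18 triol
Product: 19 [(2S,3R,4S)-4-(benzyloxy)-4-[4-(benzyloxy)-3-methoxybenzyl]-2-{3-methoxy-4-[(triisopropylsilyl)oxy]phenyl}oxolan-3-yl]methanol
Conditions: camphorsulfonic acid (cat.), CH2Cl2, −20 → 0 °C, short contact; Et3N quench
Reagents that add atoms: none
Why: Acid-catalysed SN1 cycloetherification: the para-silyloxy-stabilised benzylic cation is captured by the C5 hydroxyl in a five-membered closure (the other primary hydroxyl could only give an oxetane). Reversible ionisation places ring B trans to the C3 hydroxymethyl, which sets C2 as S from either carbinol epimer. Low temperature and a prompt quench keep ring A from closing by Friedel–Crafts attack.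

Step 13
Reactants: 19 silyl-protected oxolane
Product: 20 4-[(2S,3R,4S)-4-(benzyloxy)-4-[4-(benzyloxy)-3-methoxybenzyl]-3-(hydroxymethyl)oxolan-2-yl]-2-methoxyphenol
Conditions: Bu4NF, THF, 0 °C; NH4Cl (aq)
Reagents that add atoms: none
Why: Fluoride cleaves the aryl silyl ether within minutes; benzyl ethers, the primary alcohol and the benzylic ether are unaffected.

Step 14
Reactants: 20 ring B phenol; 21 (4S)-4-benzyl-3-(chloroacetyl)-1,3-oxazolidin-2-one
Product: 22 (4S)-4-benzyl-3-[({4-[(2S,3R,4S)-4-(benzyloxy)-4-[4-(benzyloxy)-3-methoxybenzyl]-3-(hydroxymethyl)oxolan-2-yl]-2-methoxyphenyl}oxy)acetyl]-1,3-oxazolidin-2-one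
Conditions: K2CO3, DMF, rt
Reagents that add atoms: none
Why: Williamson etherification: carbonate deprotonates only the phenol, and the phenoxide displaces chloride from the activated α-chloro imide faster than it attacks either carbonyl; the primary alcohol stays free.

Step 15
Reactants: 22 aryloxyacetyl imide; 23 4-(benzyloxy)-3-methoxybenzaldehyde
Product: 25 (4S)-4-benzyl-3-[(2S,3R)-3-[4-(benzyloxy)-3-methoxyphenyl]-3-hydroxy-2-(ring B aryloxy)propanoyl]-1,3-oxazolidin-2-one (syn adduct; ring B aryloxy = the oxolane-bearing aryloxy group of 22), via dibutylboron Z-enolate 24 (not isolated)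
Conditions: Bu2BOTf (2.3 equiv), i-Pr2NEt, CH2Cl2, −78 → 0 °C; 23, −78 → 0 °C; pH 7 buffer, MeOH, H2O2, 0 °C
Reagents that add atoms: none
Why: Evans syn aldol: soft enolisation gives the Z boron enolate (the extra equivalent of Bu2BOTf caps the free primary hydroxyl as its borinate, which the oxidative work-up removes). The closed Zimmerman–Traxler chair with the dipole-opposed (S) auxiliary delivers the aldehyde to the enolate face away from the benzyl group. This sets C8'' in its final configuration and C7'' provisionally as the syn (threo) partner.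

Step 16
Reactants: 25 syn aldol adduct
Product: 26 bis(4-nitrobenzoate) of 25 with inverted carbinol: (2S,3S)-3-(4-nitrobenzoyloxy) acyl chain, and the C3 hydroxymethyl of the oxolane as its 4-nitrobenzoate
Conditions: 4-nitrobenzoic acid, PPh3, DIAD (3 equiv each), THF, 0 °C → rt
Reagents that add atoms: 4-nitrobenzoic acid, O=C(O)c1ccc(cc1)[N+](=O)[O-]
Why: Mitsunobu esterification: the carboxylate displaces the alkoxyphosphonium group at the secondary benzylic carbon with inversion, turning the syn pair into the required anti (erythro) pair with C7'' as S. The primary hydroxyl is simply esterified without stereochemical consequence, and the tertiary benzyl ether is inert.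

Step 17
Reactants: 26 bis(4-nitrobenzoate) imide
Product: 27 (1S,2R)-1-[4-(benzyloxy)-3-methoxyphenyl]-2-{4-[(2S,3R,4S)-4-(benzyloxy)-4-[4-(benzyloxy)-3-methoxybenzyl]-3-(hydroxymethyl)oxolan-2-yl]-2-methoxyphenoxy}propane-1,3-diol
Conditions: LiBH4, H2O (2 equiv), THF, 0 °C → rt
Reagents that add atoms: none
Why: Reductive cleavage of the N-acyl oxazolidinone to the primary alcohol C9'' with release of the auxiliary; the same reagent reduces both nitrobenzoates, and the medium is not basic enough to epimerise C8''.

Step 18
Reactants: 27 tris(benzyl ether)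
Product: 28 (1S,2R)-1-(4-hydroxy-3-methoxyphenyl)-2-{4-[(2S,3R,4S)-4-hydroxy-4-(4-hydroxy-3-methoxybenzyl)-3-(hydroxymethyl)oxolan-2-yl]-2-methoxyphenoxy}propane-1,3-diol (CNP0391650.1)
Conditions: H2 (1 atm), Pd(OH)2/C, EtOAc/MeOH, rt, uptake monitored
Reagents that add atoms: none
Why: Catalytic hydrogenolysis removes the two aryl benzyl ethers and the tertiary alkyl benzyl ether under neutral conditions; stopping at the calculated uptake keeps the benzylic C7''–OH and C2–O1 bonds, and no stereocentre is involved.

## Compound list

1 | furfural | O=Cc1ccco1 | starting material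
2 | 5-hydroxyfuran-2(5H)-one (racemic) | O=C1OC(O)C=C1 | intermediate
3 | (−)-menthol, (1R,2S,5R)-2-isopropyl-5-methylcyclohexan-1-ol | C[C@@H]1CC[C@H]([C@@H](C1)O)C(C)C | starting material
4 | (5R)-5-[(1R,2S,5R)-menthyloxy]furan-2(5H)-one | O=C1O[C@@H](O[C@@H]2C[C@H](C)CC[C@H]2C(C)C)C=C1 | intermediate
5 | (3S,4R,5R)-3,4-dihydroxy-5-[(1R,2S,5R)-menthyloxy]dihydrofuran-2(3H)-one | O=C1O[C@@H](O[C@@H]2C[C@H](C)CC[C@H]2C(C)C)[C@H](O)[C@@H]1O | intermediate
6 | (3S,4R,5R)-3,4-bis(benzyloxy)-5-[(1R,2S,5R)-menthyloxy]dihydrofuran-2(3H)-one | O=C1O[C@@H](O[C@@H]2C[C@H](C)CC[C@H]2C(C)C)[C@H](OCc2ccccc2)[C@@H]1OCc1ccccc1 | intermediate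
7 | (5R)-3-(benzyloxy)-5-[(1R,2S,5R)-menthyloxy]furan-2(5H)-one | O=C1O[C@@H](O[C@@H]2C[C@H](C)CC[C@H]2C(C)C)C=C1OCc1ccccc1 | intermediate
8 | vanillin | COc1cc(C=O)ccc1O | starting material
9 | 3-methoxy-4-[(triisopropylsilyl)oxy]benzaldehyde | COc1cc(C=O)ccc1O[Si](C(C)C)(C(C)C)C(C)C | intermediate
10 | propane-1,3-dithiol | SCCCS | starting material
11 | 2-{3-methoxy-4-[(triisopropylsilyl)oxy]phenyl}-1,3-dithiane | COc1cc(C2SCCCS2)ccc1O[Si](C(C)C)(C(C)C)C(C)C | intermediate
12 | [4-(benzyloxy)-3-methoxyphenyl]methanol | COc1cc(CO)ccc1OCc1ccccc1 | starting material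
13 | 4-(benzyloxy)-3-methoxybenzyl bromide | COc1cc(CBr)ccc1OCc1ccccc1 | intermediate
14 | 2-lithio-2-{3-methoxy-4-[(triisopropylsilyl)oxy]phenyl}-1,3-dithiane | COc1cc(C2([Li])SCCCS2)ccc1O[Si](C(C)C)(C(C)C)C(C)C | intermediate (not isolated)
15 | lithium (4R,5R)-3-(benzyloxy)-4-(2-aryl-1,3-dithian-2-yl)-5-(menthyloxy)-4,5-dihydrofuran-2-olate (aryl as in 11) | [Li]OC1=C(OCc2ccccc2)[C@@H](C2(c3ccc(O[Si](C(C)C)(C(C)C)C(C)C)c(OC)c3)SCCCS2)[C@H](O[C@@H]2C[C@H](C)CC[C@H]2C(C)C)O1 | intermediate (not isolated)
16 | (3S,4R,5R)-3-(benzyloxy)-3-[4-(benzyloxy)-3-methoxybenzyl]-4-(2-{3-methoxy-4-[(triisopropylsilyl)oxy]phenyl}-1,3-dithian-2-yl)-5-[(1R,2S,5R)-menthyloxy]dihydrofuran-2(3H)-one | COc1cc(C[C@@]2(OCc3ccccc3)C(=O)O[C@@H](O[C@@H]3C[C@H](C)CC[C@H]3C(C)C)[C@@H]2C2(c3ccc(O[Si](C(C)C)(C(C)C)C(C)C)c(OC)c3)SCCCS2)ccc1OCc1ccccc1 | intermediate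
17 | (3S,4R,5R)-3-(benzyloxy)-3-[4-(benzyloxy)-3-methoxybenzyl]-4-{3-methoxy-4-[(triisopropylsilyl)oxy]benzoyl}-5-[(1R,2S,5R)-menthyloxy]dihydrofuran-2(3H)-one | COc1cc(C[C@@]2(OCc3ccccc3)C(=O)O[C@@H](O[C@@H]3C[C@H](C)CC[C@H]3C(C)C)[C@@H]2C(=O)c2ccc(O[Si](C(C)C)(C(C)C)C(C)C)c(OC)c2)ccc1OCc1ccccc1 | intermediate
18 | (2S,3R)-2-(benzyloxy)-2-[4-(benzyloxy)-3-methoxybenzyl]-3-(hydroxy{3-methoxy-4-[(triisopropylsilyl)oxy]phenyl}methyl)butane-1,4-diol (carbinol epimers) | COc1cc(C[C@@](OCc2ccccc2)(CO)[C@H](CO)C(O)c2ccc(O[Si](C(C)C)(C(C)C)C(C)C)c(OC)c2)ccc1OCc1ccccc1 | intermediate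
19 | [(2S,3R,4S)-4-(benzyloxy)-4-[4-(benzyloxy)-3-methoxybenzyl]-2-{3-methoxy-4-[(triisopropylsilyl)oxy]phenyl}oxolan-3-yl]methanol | COc1cc(C[C@@]2(OCc3ccccc3)CO[C@H](c3ccc(O[Si](C(C)C)(C(C)C)C(C)C)c(OC)c3)[C@H]2CO)ccc1OCc1ccccc1 | intermediate
20 | 4-[(2S,3R,4S)-4-(benzyloxy)-4-[4-(benzyloxy)-3-methoxybenzyl]-3-(hydroxymethyl)oxolan-2-yl]-2-methoxyphenol | COc1cc(C[C@@]2(OCc3ccccc3)CO[C@H](c3ccc(O)c(OC)c3)[C@H]2CO)ccc1OCc1ccccc1 | intermediate
21 | (4S)-4-benzyl-3-(chloroacetyl)-1,3-oxazolidin-2-one | O=C1OC[C@H](Cc2ccccc2)N1C(=O)CCl | starting material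
22 | (4S)-4-benzyl-3-[(ring B aryloxy)acetyl]-1,3-oxazolidin-2-one, the O-alkylation product of 20 | COc1cc(C[C@@]2(OCc3ccccc3)CO[C@H](c3ccc(OCC(=O)N4[C@@H](Cc5ccccc5)COC4=O)c(OC)c3)[C@H]2CO)ccc1OCc1ccccc1 | intermediate
23 | 4-(benzyloxy)-3-methoxybenzaldehyde | COc1cc(C=O)ccc1OCc1ccccc1 | starting material
24 | dibutylboron Z-enolate of 22, primary hydroxyl as its dibutylborinate | COc1cc(C[C@@]2(OCc3ccccc3)CO[C@H](c3ccc(O/C=C(\OB(CCCC)CCCC)N4[C@@H](Cc5ccccc5)COC4=O)c(OC)c3)[C@H]2COB(CCCC)CCCC)ccc1OCc1ccccc1 | intermediate (not isolated)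
25 | (4S)-4-benzyl-3-[(2S,3R)-3-[4-(benzyloxy)-3-methoxyphenyl]-3-hydroxy-2-(ring B aryloxy)propanoyl]-1,3-oxazolidin-2-one (syn) | COc1cc(C[C@@]2(OCc3ccccc3)CO[C@H](c3ccc(O[C@H](C(=O)N4[C@@H](Cc5ccccc5)COC4=O)[C@H](O)c4ccc(OCc5ccccc5)c(OC)c4)c(OC)c3)[C@H]2CO)ccc1OCc1ccccc1 | intermediate
26 | (2S,3S)-configured bis(4-nitrobenzoate): inverted benzylic ester and primary ester of 25 | COc1cc(C[C@@]2(OCc3ccccc3)CO[C@H](c3ccc(O[C@H](C(=O)N4[C@@H](Cc5ccccc5)COC4=O)[C@@H](OC(=O)c4ccc([N+](=O)[O-])cc4)c4ccc(OCc5ccccc5)c(OC)c4)c(OC)c3)[C@H]2COC(=O)c2ccc([N+](=O)[O-])cc2)ccc1OCc1ccccc1 | intermediate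
27 | (1S,2R)-1-[4-(benzyloxy)-3-methoxyphenyl]-2-{4-[(2S,3R,4S)-4-(benzyloxy)-4-[4-(benzyloxy)-3-methoxybenzyl]-3-(hydroxymethyl)oxolan-2-yl]-2-methoxyphenoxy}propane-1,3-diol | COc1cc(C[C@@]2(OCc3ccccc3)CO[C@H](c3ccc(O[C@H](CO)[C@@H](O)c4ccc(OCc5ccccc5)c(OC)c4)c(OC)c3)[C@H]2CO)ccc1OCc1ccccc1 | intermediate
28 | (1S,2R)-1-(4-hydroxy-3-methoxyphenyl)-2-{4-[(2S,3R,4S)-4-hydroxy-4-(4-hydroxy-3-methoxybenzyl)-3-(hydroxymethyl)oxolan-2-yl]-2-methoxyphenoxy}propane-1,3-diol | COc1cc(C[C@@]2(O)CO[C@H](c3ccc(O[C@H](CO)[C@@H](O)c4ccc(O)c(OC)c4)c(OC)c3)[C@H]2CO)ccc1O | target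

## Step count and least certain steps

Total step count: 18. Longest linear sequence: 15 steps (steps 1 to 5, then 9 to 18). Steps 6 to 7 and step 8 are side branches.

Step 9 (key step). The likeliest failure is sluggish C-alkylation of the crowded tetrasubstituted α-alkoxy enolate, so that proton quench or O-alkylation takes over. The α-alkoxy group also lowers the electrophilicity of the β-carbon, which may let 1,2-addition or γ-deprotonation compete with the conjugate addition. The fallback sets out from 11 and 7 (through enolate 15) and comes back at 16. The enolate is trapped with aldehyde 23 in place of bromide 13, since an aldehyde reacts with a hindered enolate far more readily than an alkyl halide. This gives the aldol adduct, the α-[aryl(hydroxy)methyl] lactone F1, as a carbinol mixture with the new C–C bond again anti to the dithianyl group. Ionic hydrogenation of the electron-rich benzylic carbinol (Et3SiH, CF3CO2H, CH2Cl2, −40 °C) then removes the hydroxyl and gives 16.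

Step 12. The benzylic cation may be captured irreversibly by ring A (Friedel–Crafts closure to an aryltetralin) before or after ether formation, and equilibration at C2 may stay incomplete if the acid contact is kept short enough to avoid this. The fallback sets out from 18 and comes back at 20. Desilylation first (Bu4NF, THF, 0 °C) gives the phenolic triol F2. A free para-hydroxybenzylic alcohol loses water under much weaker activation (buffered aqueous MeCN, gentle warming) by way of a neutral para-quinone methide. The C5 hydroxyl captures it in a 1,6-addition, and a neutral quinone methide is a far poorer partner for ring A than a cation in acid. The product is 20 itself, so step 13 is not needed.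

Step 16. The alkoxyphosphonium intermediate sits on an electron-rich benzylic carbon and may ionise, losing stereochemical fidelity at C7'', or it may undergo E1cB elimination across C7''–C8''. The fallback sets out from 20 and comes back at 27. Alkylation of 20 with the enantiomeric reagent (4R)-4-benzyl-3-(chloroacetyl)-1,3-oxazolidin-2-one (K2CO3, DMF) gives the (4R) aryloxyacetyl imide F3. A magnesium-catalysed anti aldol with 23 (MgCl2 cat., Et3N, Me3SiCl, EtOAc, rt; then CF3CO2H, MeOH) runs through the chelated enolate and is expected to give the anti adduct F4 with C7'' and C8'' as required and no inversion step. LiBH4 then gives 27.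

Step 18. Over-reduction may occur: the hindered tertiary benzyl ether is cleaved slowly, and the benzylic C7''–O or C2–O1 bond may be hydrogenolysed in the meantime. The fallback sets out from 19 and comes back at 28. The benzyl groups are removed early, when no side chain is present: hydrogenolysis of 19 (H2, Pd/C, EtOAc) gives the silyl-protected diol phenol F5. Selective phenol benzylation (BnBr, K2CO3, acetone) gives the ring A benzyl ether with free tertiary hydroxyl F6. This is taken through the operations of steps 13 to 17: the ring B phenol F7, the aryloxyacetyl imide F8, the syn aldol adduct F9 (one more equivalent of Bu2BOTf), the bis(4-nitrobenzoate) F10 and the bis(benzyl ether) pentol F11. The last hydrogenolysis then only has to cleave two fast-reacting aryl benzyl ethers to reach 28.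

Step 5. The amidine base may deprotonate the product at the γ-position (C5), forming an oxyfuran, which would epimerise the acetal centre and erode the stereocontrol of step 9. The fallback sets out from 5 and comes back at 7. Acetylation (Ac2O, Et3N, DMAP cat., CH2Cl2) gives the diacetate F12. This loses acetic acid under the same mild amine, because a β-acetoxy group leaves far more readily than a β-benzyloxy group, and gives the enol acetate F13. Brief cold methanolysis (K2CO3 cat., MeOH, −20 °C) frees the enol, 3-hydroxy-5-(menthyloxy)furan-2(5H)-one F14. O-Benzylation (BnBr, Ag2O, CH2Cl2) gives 7.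

## Further compounds

F1 | step 9 | (3R,4R,5R)-3-(benzyloxy)-3-{[4-(benzyloxy)-3-methoxyphenyl](hydroxy)methyl}-4-(2-aryl-1,3-dithian-2-yl)-5-(menthyloxy)dihydrofuran-2(3H)-one (carbinol epimers) | COc1cc(C(O)[C@@]2(OCc3ccccc3)C(=O)O[C@@H](O[C@@H]3C[C@H](C)CC[C@H]3C(C)C)[C@@H]2C2(c3ccc(O[Si](C(C)C)(C(C)C)C(C)C)c(OC)c3)SCCCS2)ccc1OCc1ccccc1
F2 | step 12 | (2S,3R)-2-(benzyloxy)-2-[4-(benzyloxy)-3-methoxybenzyl]-3-[hydroxy(4-hydroxy-3-methoxyphenyl)methyl]butane-1,4-diol | COc1cc(C[C@@](OCc2ccccc2)(CO)[C@H](CO)C(O)c2ccc(O)c(OC)c2)ccc1OCc1ccccc1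
F3 | step 16 | (4R)-4-benzyl-3-[(ring B aryloxy)acetyl]-1,3-oxazolidin-2-one, from 20 | COc1cc(C[C@@]2(OCc3ccccc3)CO[C@H](c3ccc(OCC(=O)N4[C@H](Cc5ccccc5)COC4=O)c(OC)c3)[C@H]2CO)ccc1OCc1ccccc1
F4 | step 16 | (4R)-4-benzyl-3-[(2S,3S)-3-[4-(benzyloxy)-3-methoxyphenyl]-3-hydroxy-2-(ring B aryloxy)propanoyl]-1,3-oxazolidin-2-one (anti) | COc1cc(C[C@@]2(OCc3ccccc3)CO[C@H](c3ccc(O[C@H](C(=O)N4[C@H](Cc5ccccc5)COC4=O)[C@@H](O)c4ccc(OCc5ccccc5)c(OC)c4)c(OC)c3)[C@H]2CO)ccc1OCc1ccccc1
F5 | step 18 | (3S,4R,5S)-3-(4-hydroxy-3-methoxybenzyl)-4-(hydroxymethyl)-5-{3-methoxy-4-[(triisopropylsilyl)oxy]phenyl}oxolan-3-ol | COc1cc(C[C@@]2(O)CO[C@H](c3ccc(O[Si](C(C)C)(C(C)C)C(C)C)c(OC)c3)[C@H]2CO)ccc1O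
F6 | step 18 | (3S,4R,5S)-3-[4-(benzyloxy)-3-methoxybenzyl]-4-(hydroxymethyl)-5-{3-methoxy-4-[(triisopropylsilyl)oxy]phenyl}oxolan-3-ol | COc1cc(C[C@@]2(O)CO[C@H](c3ccc(O[Si](C(C)C)(C(C)C)C(C)C)c(OC)c3)[C@H]2CO)ccc1OCc1ccccc1
F7 | step 18 | (3S,4R,5S)-3-[4-(benzyloxy)-3-methoxybenzyl]-5-(4-hydroxy-3-methoxyphenyl)-4-(hydroxymethyl)oxolan-3-ol | COc1cc(C[C@@]2(O)CO[C@H](c3ccc(O)c(OC)c3)[C@H]2CO)ccc1OCc1ccccc1
F8 | step 18 | (4S)-4-benzyl-3-[(ring B aryloxy)acetyl]-1,3-oxazolidin-2-one with free C4 hydroxyl, from F7 | COc1cc(C[C@@]2(O)CO[C@H](c3ccc(OCC(=O)N4[C@@H](Cc5ccccc5)COC4=O)c(OC)c3)[C@H]2CO)ccc1OCc1ccccc1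
F9 | step 18 | (2S,3R) syn aldol adduct of F8 with 23 | COc1cc(C[C@@]2(O)CO[C@H](c3ccc(O[C@H](C(=O)N4[C@@H](Cc5ccccc5)COC4=O)[C@H](O)c4ccc(OCc5ccccc5)c(OC)c4)c(OC)c3)[C@H]2CO)ccc1OCc1ccccc1
F10 | step 18 | (2S,3S) bis(4-nitrobenzoate) from F9 (inverted benzylic ester, primary ester) | COc1cc(C[C@@]2(O)CO[C@H](c3ccc(O[C@H](C(=O)N4[C@@H](Cc5ccccc5)COC4=O)[C@@H](OC(=O)c4ccc([N+](=O)[O-])cc4)c4ccc(OCc5ccccc5)c(OC)c4)c(OC)c3)[C@H]2COC(=O)c2ccc([N+](=O)[O-])cc2)ccc1OCc1ccccc1
F11 | step 18 | (1S,2R)-1-[4-(benzyloxy)-3-methoxyphenyl]-2-{4-[(2S,3R,4S)-4-[4-(benzyloxy)-3-methoxybenzyl]-4-hydroxy-3-(hydroxymethyl)oxolan-2-yl]-2-methoxyphenoxy}propane-1,3-diol | COc1cc(C[C@@]2(O)CO[C@H](c3ccc(O[C@H](CO)[C@@H](O)c4ccc(OCc5ccccc5)c(OC)c4)c(OC)c3)[C@H]2CO)ccc1OCc1ccccc1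
F12 | step 5 | (3S,4R,5R)-3,4-diacetoxy-5-[(1R,2S,5R)-menthyloxy]dihydrofuran-2(3H)-one | O=C1O[C@@H](O[C@@H]2C[C@H](C)CC[C@H]2C(C)C)[C@H](OC(C)=O)[C@@H]1OC(C)=O
F13 | step 5 | (5R)-3-acetoxy-5-[(1R,2S,5R)-menthyloxy]furan-2(5H)-one | O=C1O[C@@H](O[C@@H]2C[C@H](C)CC[C@H]2C(C)C)C=C1OC(C)=O
F14 | step 5 | (5R)-3-hydroxy-5-[(1R,2S,5R)-menthyloxy]furan-2(5H)-one | O=C1O[C@@H](O[C@@H]2C[C@H](C)CC[C@H]2C(C)C)C=C1O
A1 | alternative 1 | bridgehead-hydroxy 2,6-diaryl-3,7-dioxabicyclo[3.3.0]octane (ring B mesylate, ring A benzyl ether), cis-fused | O[C@]12CO[C@H](c3ccc(OS(C)(=O)=O)c(OC)c3)[C@H]1CO[C@@H]2c1ccc(OCc2ccccc2)c(OC)c1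
A2 | alternative 1 | 2-(ring B aryl)-3-{[(ring A benzyl)oxy]methyl}oxolan-4-one, C2 and C3 as in the target, ring B as mesylate | O=C1CO[C@H](c2ccc(OS(C)(=O)=O)c(OC)c2)[C@H]1COCc1ccc(OCc2ccccc2)c(OC)c1
A3 | alternative 2 | (2S,3R,4S)-4-[4-(benzyloxy)-3-methoxybenzyl]-4-hydroxy-2-{3-methoxy-4-[(triisopropylsilyl)oxy]phenyl}oxolane-3-carbaldehyde | COc1cc(C[C@@]2(O)CO[C@H](c3ccc(O[Si](C(C)C)(C(C)C)C(C)C)c(OC)c3)[C@H]2C=O)ccc1OCc1ccccc1
A4 | alternative 2 | 1-[4-(benzyloxy)-3-methoxyphenyl]-3-hydroxypropan-2-one | COc1cc(CC(=O)CO)ccc1OCc1ccccc1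
A5 | alternative 2 | (E)-3-{3-methoxy-4-[(triisopropylsilyl)oxy]phenyl}prop-2-enal | COc1cc(/C=C/C=O)ccc1O[Si](C(C)C)(C(C)C)C(C)C
A6 | alternative 3 | olivil core with ring A pivalate and ring B benzyl ether | COc1cc(C[C@@]2(O)CO[C@H](c3ccc(OCc4ccccc4)c(OC)c3)[C@H]2CO)ccc1OC(=O)C(C)(C)C
A7 | alternative 3 | seco-lignan triol: 2-(ring A benzyl)-3-(ring B benzyl)butane-1,2,4-triol, ring A pivalate, ring B benzyl ether, C3 and C4 as in the target | COc1cc(C[C@@](O)(CO)[C@H](CO)Cc2ccc(OCc3ccccc3)c(OC)c2)ccc1OC(=O)C(C)(C)C
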